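## Retrosynthetic overview

1. The target comes from one global hydrogenolysis of a tri-acetate (two benzylic C–OAc and two ArO–Bn bonds cleaved, the primary acetate kept), itself from LiAlH4 opening and acetylation of an aldol lactone.
2. Key disconnection C8′–C7′: an aldol between the enolate of a γ-aryl-β-methyl-γ-butyrolactone (guaiacyl half) and O-benzylsyringaldehyde (syringyl half); attack anti to the ring methyl sets C8′.
3. The lactone half comes from an aryl Grignard (catechol: methylation, para-bromination, benzylation) and an α-methyl aldehyde made from (R)-β-methyl-γ-butyrolactone, which supplies C8.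
4. The aldehyde half comes from p-cresol: ring bromination, side-chain bromination/hydrolysis, Cu-catalysed methoxylation, benzylation.
5. Rings: neither arene is built. The only ring formed is a temporary γ-lactone (step 6), used as the stereocontrol template and opened in step 12.

Assumption: (R)-β-methyl-γ-butyrolactone is bought as the single enantiomer; lignan numbering is used (C7–C9 guaiacyl half, C7′–C9′ syringyl half), so the target is (8S,8′R).

## Route

**Step 1**
Reactants: 1, catechol
Product: 2, guaiacol (2-methoxyphenol)
Conditions: MeI (0.95 equiv), K2CO3, acetone, reflux; veratrole and unreacted catechol removed by base/water extraction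
Reagents that add atoms: methyl iodide, CI
Why: Williamson mono-O-methylation; the statistical by-products are easily separated.

**Step 2**
Reactants: 2, guaiacol
Product: 3, 4-bromo-2-methoxyphenol
Conditions: Bu4NBr3 (1.0 equiv), CH2Cl2–MeOH, rt
Reagents that add atoms: tetrabutylammonium tribromide, CCCC[N+](CCCC)(CCCC)CCCC.[Br-].BrBr (the Br3− anion written as bromide plus Br2)
Why: Electrophilic aromatic bromination with a mild Br+ source goes para to the free OH, the strongest director.

**Step 3**
Reactants: 3, 4-bromo-2-methoxyphenol
Product: 4, 1-(benzyloxy)-4-bromo-2-methoxybenzene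
Conditions: BnBr, K2CO3, DMF, 60 °C
Reagents that add atoms: benzyl bromide, BrCc1ccccc1
Why: Williamson etherification masks the phenol for the Grignard, enolate and hydride steps.

**Step 4**
Reactants: 5, (R)-4-methyldihydrofuran-2(3H)-one [(R)-β-methyl-γ-butyrolactone]
Product: 6, (R)-4-hydroxy-N-methoxy-N,3-dimethylbutanamide
Conditions: MeNH(OMe)·HCl (3 equiv), AlMe3 (3 equiv), CH2Cl2, 0 °C → rt
Reagents that add atoms: N,O-dimethylhydroxylamine hydrochloride, CNOC.Cl
Why: Weinreb aluminium-amide aminolysis opens the lactone and differentiates its two termini without touching the stereocentre.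

**Step 5**
Reactants: 6
Product: 7, (R)-N-methoxy-N,3-dimethyl-4-oxobutanamide
Conditions: Dess–Martin periodinane, NaHCO3, CH2Cl2, 0 °C → rt; used crude and immediately
Reagents that add atoms: none
Why: Buffered Dess–Martin oxidation gives the α-methyl aldehyde under non-epimerising conditions.

**Step 6**
Reactants: 4, aryl bromide; 7, aldehyde
Product: 8, (4R)-5-[4-(benzyloxy)-3-methoxyphenyl]-4-methyldihydrofuran-2(3H)-one, as a mixture of C5 epimers (cis expected major)
Conditions: 4, Mg, cat. I2, THF, 40 °C; add ArMgBr (1.05 equiv) to 7, THF, −78 °C; aq. NH4Cl; then cat. TsOH, toluene, rt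
Reagents that add atoms: none (Mg only converts 4 into the Grignard reagent)
Why: Chemoselective Grignard addition to the aldehyde (the Weinreb amide is inert at −78 °C) and lactonisation with loss of MeNHOMe; C4 (future C8) is carried from 5, and the uncontrolled C5 carbinol is reduced to CH2 in step 14.

**Step 7**
Reactants: 9, p-cresol
Product: 10, 2,6-dibromo-4-methylphenol
Conditions: Br2 (2.05 equiv), CH2Cl2, 0 °C → rt
Reagents that add atoms: bromine, BrBr
Why: Electrophilic bromination can only go to the two positions ortho to OH because the para position is blocked.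

**Step 8**
Reactants: 10
Product: 11, 3,5-dibromo-4-hydroxybenzaldehyde
Conditions: Br2 (2.1 equiv), o-dichlorobenzene, 150–160 °C; then H2O, 100 °C
Reagents that add atoms: water, O
Why: High-temperature side-chain bromination gives the benzal bromide, which hydrolyses to the aldehyde (the established industrial p-cresol process).

**Step 9**
Reactants: 11
Product: 12, syringaldehyde (4-hydroxy-3,5-dimethoxybenzaldehyde)
Conditions: NaOMe (5 equiv), CuCl (15 mol %), DMF–MeOH, 115 °C; acidic work-up
Reagents that add atoms: sodium methoxide, C[O-].[Na+]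
Why: Copper-catalysed Ullmann-type methoxylation replaces both aryl bromides.

**Step 10**
Reactants: 12
Product: 13, 4-(benzyloxy)-3,5-dimethoxybenzaldehyde
Conditions: BnBr, K2CO3, DMF, 60 °C
Reagents that add atoms: benzyl bromide, BrCc1ccccc1
Why: Williamson etherification protects the phenol so the aldehyde can meet a lithium enolate.

**Step 11 (fragment coupling)**
Reactants: 8, lactone; 13, aldehyde
Product: 14, (3S,4R)-5-[4-(benzyloxy)-3-methoxyphenyl]-3-{[4-(benzyloxy)-3,5-dimethoxyphenyl](hydroxy)methyl}-4-methyldihydrofuran-2(3H)-one (3,4-trans; epimeric at C5 and at the carbinol carbon)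
Conditions: LDA (1.1 equiv), THF, −78 °C, 45 min; then 13, −78 °C, 1.5 h; AcOH quench at −78 °C
Reagents that add atoms: none
Why: Lithium-enolate aldol addition occurs on the face anti to the C4 methyl (both C5 epimers of 8 converge on the same C3 configuration), setting C8′ trans to C8; the aldehyde is non-enolisable.

**Step 12**
Reactants: 14
Product: 15, (2R,3R)-1-[4-(benzyloxy)-3-methoxyphenyl]-4-[4-(benzyloxy)-3,5-dimethoxyphenyl]-3-(hydroxymethyl)-2-methylbutane-1,4-diol (epimeric at C1 and C4)
Conditions: LiAlH4 (3 equiv), THF, −20 → 0 °C; Rochelle-salt work-up (no acid)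
Reagents that add atoms: none
Why: Hydride reduction opens the lactone to the primary alcohol (future CH2OAc) and the C7 benzylic alcohol; the acid-free work-up avoids tetrahydrofuran or aryltetralin formation.

**Step 13**
Reactants: 15
Product: 16, (2R,3R)-3-(acetoxymethyl)-1-[4-(benzyloxy)-3-methoxyphenyl]-4-[4-(benzyloxy)-3,5-dimethoxyphenyl]-2-methylbutane-1,4-diyl diacetate (epimeric at C1 and C4)
Conditions: Ac2O (6 equiv), pyridine, cat. DMAP, CH2Cl2, 0 °C → rt
Reagents that add atoms: acetic anhydride, CC(=O)OC(C)=O
Why: DMAP-catalysed peracetylation installs the required primary acetate while both phenols are still benzylated, and activates the two benzylic oxygens for removal.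

**Step 14**
Reactants: 16
Product: 17, (2R,3S)-2-(4-hydroxy-3,5-dimethoxybenzyl)-4-(4-hydroxy-3-methoxyphenyl)-3-methylbutyl acetate (target)
Conditions: H2 (3–4 atm), 10% Pd/C, EtOAc–AcOH (20:1), rt
Reagents that add atoms: none
Why: Catalytic hydrogenolysis cleaves both electron-rich benzylic C–OAc bonds and both O-benzyl ethers while the primary alkyl acetate and the non-benzylic C8/C8′ stereocentres are untouched.

## Compound list

1 | catechol | Oc1ccccc1O | starting material
2 | guaiacol | COc1ccccc1O | intermediate
3 | 4-bromo-2-methoxyphenol | COc1cc(Br)ccc1O | intermediate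
4 | 1-(benzyloxy)-4-bromo-2-methoxybenzene | COc1cc(Br)ccc1OCc1ccccc1 | intermediate
5 | (R)-4-methyldihydrofuran-2(3H)-one | C[C@@H]1CC(=O)OC1 | starting material
6 | (R)-4-hydroxy-N-methoxy-N,3-dimethylbutanamide | C[C@@H](CO)CC(=O)N(C)OC | intermediate
7 | (R)-N-methoxy-N,3-dimethyl-4-oxobutanamide | C[C@@H](C=O)CC(=O)N(C)OC | intermediate
8 | (4R)-5-[4-(benzyloxy)-3-methoxyphenyl]-4-methyldihydrofuran-2(3H)-one (C5 epimers) | C[C@@H]1CC(=O)OC1c1ccc(OCc2ccccc2)c(OC)c1 | intermediate
9 | p-cresol | Cc1ccc(O)cc1 | starting material
10 | 2,6-dibromo-4-methylphenol | Cc1cc(Br)c(O)c(Br)c1 | intermediate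
11 | 3,5-dibromo-4-hydroxybenzaldehyde | O=Cc1cc(Br)c(O)c(Br)c1 | intermediate
12 | syringaldehyde | COc1cc(C=O)cc(OC)c1O | intermediate
13 | 4-(benzyloxy)-3,5-dimethoxybenzaldehyde | COc1cc(C=O)cc(OC)c1OCc1ccccc1 | intermediate
14 | (3S,4R)-aldol lactone (epimeric at C5 and carbinol C) | C[C@@H]1[C@@H](C(O)c2cc(OC)c(OCc3ccccc3)c(OC)c2)C(=O)OC1c1ccc(OCc2ccccc2)c(OC)c1 | intermediate
15 | (2R,3R)-triol (epimeric at both benzylic carbinols) | C[C@@H](C(O)c1ccc(OCc2ccccc2)c(OC)c1)[C@@H](C(O)c1cc(OC)c(OCc2ccccc2)c(OC)c1)CO | intermediate
16 | (2R,3R)-triacetate (epimeric at both benzylic carbons) | C[C@@H](C(OC(C)=O)c1ccc(OCc2ccccc2)c(OC)c1)[C@@H](C(OC(C)=O)c1cc(OC)c(OCc2ccccc2)c(OC)c1)COC(C)=O | intermediate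
17 | (2R,3S)-2-(4-hydroxy-3,5-dimethoxybenzyl)-4-(4-hydroxy-3-methoxyphenyl)-3-methylbutyl acetate | COc1cc(C[C@H](C)[C@H](COC(C)=O)Cc2cc(OC)c(O)c(OC)c2)ccc1O | target

## Summary

Total step count: 14.

Longest linear sequence: 8 steps (catechol: steps 1, 2, 3, 6, 11–14; equally p-cresol: steps 7–14).

Steps most likely to fail:

- **Step 6 (with aldehyde 7).** The α-methyl aldehyde may epimerise, the Grignard may attack the Weinreb amide, and the product is a C5 epimer mixture. Fallback: build 8 by asymmetric anti-crotylation. Convert 4 to 4-(benzyloxy)-3-methoxybenzaldehyde (n-BuLi, DMF), crotylate with the appropriate antipode of an (E)-crotyl-Ipc2B reagent, then hydroborate (9-BBN/H2O2) and lactonise (TEMPO/PhI(OAc)2). This gives trans-(4R,5R)-8 as a single isomer.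
- **Step 11 (aldol coupling).** Retro-aldol, sluggish addition to the electron-rich aldehyde, or imperfect 3,4-trans control are the risks. Fallback: irreversible SN2 alkylation of the same enolate with 4-(benzyloxy)-3,5-dimethoxybenzyl bromide (13 → NaBH4 → PBr3). This gives the 3,4-trans benzyl lactone directly and leaves only one benzylic C–O for the endgame.
- **Step 14 (double benzylic hydrogenolysis).** Incomplete C–O cleavage, elimination/re-reduction that would scramble C8/C8′, or aryltetralin formation are the risks. Fallback: avoid benzylic oxygen altogether with an auxiliary route. Open 5 to ethyl (R)-4-iodo-3-methylbutanoate (TMSI, then EtOH), form the zinc reagent and Negishi-couple it with 4. Hydrolyse, attach an Evans oxazolidinone, and benzylate the enolate with the syringyl benzyl bromide. Then LiBH4, Ac2O, and a simple O-debenzylation.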